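## Retrosynthetic overview

1. Target ⇐ its bis-O-benzyl ether (hydrogenolysis last); the CH2OH group ⇐ CH2NO2 (Nef reaction, then aldehyde reduction).
2. Oxolane ring (the only ring made) ⇐ intramolecular 5-exo Michael addition: the C3–C4 bond forms from a ketone enolate onto a tethered (E)-nitroalkene.
3. The O1–C5 tether ⇐ oxa-Michael union of fragment A (aryl vinyl ketone) with fragment B ((S)-γ-hydroxy nitroalkene), run in the same flask as the ring closure.
4. Fragment A ⇐ Weinreb amide + CH2=CHMgBr ⇐ methyl isovanillate. Fragment B ⇐ alkene nitration ⇐ lipase resolution ⇐ vinyl addition to O-benzylisovanillin.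
5. Ring order: both benzene rings are bought; the oxolane closes in step 7. C2 comes from the resolution, C3 from substrate control in the cyclisation, C4 by equilibration.

Assumption: methyl 3-hydroxy-4-methoxybenzoate and 3-(benzyloxy)-4-methoxybenzaldehyde are taken as cheap catalogue chemicals.

## Route

**Step 1**
Reactants: 1 methyl 3-hydroxy-4-methoxybenzoate
Product: 2 methyl 3-(benzyloxy)-4-methoxybenzoate
Conditions: BnBr, K2CO3, DMF, 60 °C
Reagents that add atoms: benzyl bromide BrCc1ccccc1
Why: Williamson ether synthesis, in which the phenoxide formed with K2CO3 is benzylated cleanly while the methyl ester is untouched.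

**Step 2**
Reactants: 2 methyl 3-(benzyloxy)-4-methoxybenzoate
Product: 3 3-(benzyloxy)-N,4-dimethoxy-N-methylbenzamide
Conditions: MeNH(OMe)·HCl, (CH3)2CHMgCl, THF, −20 °C; aq. NH4Cl
Reagents that add atoms: N,O-dimethylhydroxylamine hydrochloride CNOC.Cl
Why: Weinreb amide formation by direct aminolysis of the ester with the chloromagnesium amide of N,O-dimethylhydroxylamine, which leaves the aryl ethers alone.

**Step 3**
Reactants: 3 3-(benzyloxy)-N,4-dimethoxy-N-methylbenzamide
Product: 4 1-[3-(benzyloxy)-4-methoxyphenyl]prop-2-en-1-one (fragment A)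
Conditions: CH2=CHMgBr, THF, 0 °C; inverse quench into cold 1 M HCl
Reagents that add atoms: vinylmagnesium bromide C=C[Mg]Br
Why: Weinreb ketone synthesis, in which the chelated tetrahedral adduct prevents over-addition and the acidic inverse quench protonates the released MeNH(OMe) so that it cannot add back to the enone.

**Step 4**
Reactants: 5 3-(benzyloxy)-4-methoxybenzaldehyde
Product: 6 rac-1-[3-(benzyloxy)-4-methoxyphenyl]prop-2-en-1-ol
Conditions: CH2=CHMgBr, THF, −78 to 0 °C; aq. NH4Cl
Reagents that add atoms: vinylmagnesium bromide C=C[Mg]Br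
Why: Grignard 1,2-addition to a non-enolisable aryl aldehyde gives the racemic allylic alcohol whose carbinol carbon is the future C2.

**Step 5**
Reactants: 6 rac-1-[3-(benzyloxy)-4-methoxyphenyl]prop-2-en-1-ol
Product: 7 (S)-1-[3-(benzyloxy)-4-methoxyphenyl]prop-2-en-1-ol
Conditions: immobilised Candida antarctica lipase B, vinyl acetate, t-BuOMe, 30 °C, to ca. 55% conversion
Reagents that add atoms: none
Why: Enzymatic kinetic resolution by irreversible transesterification, in which the lipase acetylates the (R)-alcohol (aryl as large and vinyl as medium substituent, Kazlauskas rule) and leaves the (S)-alcohol in high ee, fixing the C2 configuration of the target.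

**Step 6**
Reactants: 7 (S)-1-[3-(benzyloxy)-4-methoxyphenyl]prop-2-en-1-ol
Product: 8 (1S,2E)-1-[3-(benzyloxy)-4-methoxyphenyl]-3-nitroprop-2-en-1-ol (fragment B)
Conditions: AgNO2, TEMPO (0.4 equiv), 4 Å MS, ClCH2CH2Cl, 70 °C
Reagents that add atoms: silver nitrite [Ag+].[O-]N=O
Why: Radical nitration of a terminal alkene, in which the NO2 radical adds to the CH2 terminus, TEMPO traps the secondary radical and loss of TEMPO-H gives the (E)-nitroalkene without touching the carbinol stereocentre.

**Step 7**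
Reactants: 4 1-[3-(benzyloxy)-4-methoxyphenyl]prop-2-en-1-one; 8 (1S,2E)-1-[3-(benzyloxy)-4-methoxyphenyl]-3-nitroprop-2-en-1-ol
Product: 10 [3-(benzyloxy)-4-methoxyphenyl][(3S,4R,5S)-5-[3-(benzyloxy)-4-methoxyphenyl]-4-(nitromethyl)oxolan-3-yl]methanone, via nitroalkenyl ether 9 (not isolated)
Conditions: (CF3SO2)2NH (5 mol %), CH2Cl2, 0 °C to rt; then THF, LiN(SiMe3)2, −78 °C; AcOH
Reagents that add atoms: none
Why: Acid-catalysed oxa-Michael addition of the alcohol to the vinyl ketone builds ether 9, and kinetic enolisation of its ketone then triggers a 5-exo-trig intramolecular Michael addition to the (E)-nitroalkene that closes the oxolane, with C3 set trans to the C2 aryl group through a chair-like transition state (aryl pseudo-equatorial) and the epimerisable C4 ending trans to C3 (thermodynamic, secured again in step 8).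

**Step 8**
Reactants: 10 [3-(benzyloxy)-4-methoxyphenyl][(3S,4R,5S)-5-[3-(benzyloxy)-4-methoxyphenyl]-4-(nitromethyl)oxolan-3-yl]methanone
Product: 13 [3-(benzyloxy)-4-methoxyphenyl][(3S,4R,5S)-5-[3-(benzyloxy)-4-methoxyphenyl]-4-(hydroxymethyl)oxolan-3-yl]methanone, via sodium nitronate 11 (not isolated), via aldehyde 12 (not isolated)
Conditions: NaOMe, MeOH/CH2Cl2, 0 °C; O3, −78 °C; then NaBH4, −78 to −40 °C
Reagents that add atoms: ozone [O-][O+]=O
Why: Nef reaction in its ozonolytic form, in which methoxide makes nitronate 11 (and equilibrates C4 to the all-trans arrangement), ozone cleaves the C=N bond to aldehyde 12, and NaBH4 at −78 °C reduces the aldehyde but not the hindered electron-rich aryl ketone, so C2 and C3 are carried over unchanged.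

**Step 9**
Reactants: 13 [3-(benzyloxy)-4-methoxyphenyl][(3S,4R,5S)-5-[3-(benzyloxy)-4-methoxyphenyl]-4-(hydroxymethyl)oxolan-3-yl]methanone
Product: 14 (3-hydroxy-4-methoxyphenyl)[(3S,4R,5S)-5-(3-hydroxy-4-methoxyphenyl)-4-(hydroxymethyl)oxolan-3-yl]methanone
Conditions: H2 (1 atm), 10% Pd/C, EtOAc, rt
Reagents that add atoms: none
Why: Catalytic hydrogenolysis of the two aryl benzyl ethers, which under neutral conditions at 1 atm is much faster than reduction of the aryl ketone or cleavage of the cyclic benzylic C–O bond and touches no stereocentre.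

## Compound list

1 | methyl 3-hydroxy-4-methoxybenzoate | COC(=O)c1ccc(OC)c(O)c1 | starting material
2 | methyl 3-(benzyloxy)-4-methoxybenzoate | COC(=O)c1ccc(OC)c(OCc2ccccc2)c1 | intermediate
3 | 3-(benzyloxy)-N,4-dimethoxy-N-methylbenzamide | CON(C)C(=O)c1ccc(OC)c(OCc2ccccc2)c1 | intermediate
4 | 1-[3-(benzyloxy)-4-methoxyphenyl]prop-2-en-1-one (fragment A) | C=CC(=O)c1ccc(OC)c(OCc2ccccc2)c1 | intermediate
5 | 3-(benzyloxy)-4-methoxybenzaldehyde | O=Cc1ccc(OC)c(OCc2ccccc2)c1 | starting material
6 | rac-1-[3-(benzyloxy)-4-methoxyphenyl]prop-2-en-1-ol | C=CC(O)c1ccc(OC)c(OCc2ccccc2)c1 | intermediate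
7 | (S)-1-[3-(benzyloxy)-4-methoxyphenyl]prop-2-en-1-ol | O[C@H](c1ccc(OC)c(OCc2ccccc2)c1)C=C | intermediate
8 | (1S,2E)-1-[3-(benzyloxy)-4-methoxyphenyl]-3-nitroprop-2-en-1-ol (fragment B) | O[C@H](c1ccc(OC)c(OCc2ccccc2)c1)/C=C/[N+](=O)[O-] | intermediate
9 | 1-[3-(benzyloxy)-4-methoxyphenyl]-3-{[(1S,2E)-1-[3-(benzyloxy)-4-methoxyphenyl]-3-nitroprop-2-en-1-yl]oxy}propan-1-one | COc1ccc(C(=O)CCO[C@H](c2ccc(OC)c(OCc3ccccc3)c2)/C=C/[N+](=O)[O-])cc1OCc1ccccc1 | intermediate
10 | [3-(benzyloxy)-4-methoxyphenyl][(3S,4R,5S)-5-[3-(benzyloxy)-4-methoxyphenyl]-4-(nitromethyl)oxolan-3-yl]methanone (all-trans) | COc1ccc(C(=O)[C@@H]2CO[C@H](c3ccc(OC)c(OCc4ccccc4)c3)[C@H]2C[N+](=O)[O-])cc1OCc1ccccc1 | intermediate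
11 | sodium nitronate of 10 | COc1ccc(C(=O)[C@@H]2CO[C@H](c3ccc(OC)c(OCc4ccccc4)c3)[C@H]2C=[N+]([O-])[O-])cc1OCc1ccccc1.[Na+] | intermediate
12 | (2S,3S,4S)-4-[3-(benzyloxy)-4-methoxybenzoyl]-2-[3-(benzyloxy)-4-methoxyphenyl]oxolane-3-carbaldehyde | COc1ccc(C(=O)[C@@H]2CO[C@H](c3ccc(OC)c(OCc4ccccc4)c3)[C@H]2C=O)cc1OCc1ccccc1 | intermediate
13 | [3-(benzyloxy)-4-methoxyphenyl][(3S,4R,5S)-5-[3-(benzyloxy)-4-methoxyphenyl]-4-(hydroxymethyl)oxolan-3-yl]methanone | COc1ccc(C(=O)[C@@H]2CO[C@H](c3ccc(OC)c(OCc4ccccc4)c3)[C@H]2CO)cc1OCc1ccccc1 | intermediate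
14 | (3-hydroxy-4-methoxyphenyl)[(3S,4R,5S)-5-(3-hydroxy-4-methoxyphenyl)-4-(hydroxymethyl)oxolan-3-yl]methanone | COc1ccc(C(=O)[C@@H]2CO[C@H](c3ccc(OC)c(O)c3)[C@H]2CO)cc1O | target

## Step count and risks

Total step count: 9 (steps 1–3 make fragment A, steps 4–6 make fragment B, steps 7–9 follow their union).
Longest linear sequence: 6 steps (1, 2, 3, 7, 8, 9 or 4, 5, 6, 7, 8, 9).

Steps most likely to fail:

Step 6. The TEMPO/nitrogen-oxide system can oxidise the free benzylic allylic alcohol to the enone instead of nitrating the alkene. The fallback masks the hydroxyl first. It sets out from 7: Et3SiCl and imidazole give the triethylsilyl ether F1, AgNO2/TEMPO nitration gives the silyl-protected nitroalkene F2, and AcOH/THF/H2O removes the silyl group, coming back to the route at 8.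

Step 7. The hindered, electron-poor alcohol 8 may add sluggishly to the enone under acid. In the base stage, deprotonation at the γ-position of the nitroalkene (loss of the C2 configuration) or β-elimination of the alkoxide can compete with ring closure. The fallback changes the order of events so that the ether is made before the nitroalkene exists. It sets out from 7 and 4: oxa-Michael addition (same acid catalyst, or catalytic PMe3) gives the allyl ether ketone F3. AgNO2/TEMPO nitration of its terminal alkene then rejoins the route at 9, now isolated and purified, which is cyclised with LiN(SiMe3)2 to 10.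

Step 8. Ozone can attack the electron-rich arenes, and NaBH4 can begin to reduce the ketone if the temperature drifts. The fallback uses a hydrolytic Nef reaction and a separate reduction. It sets out from 10: NaOMe, then addition of the nitronate to H2SO4/MeOH at −40 °C, gives the dimethyl acetal F4. Aqueous CF3CO2H releases aldehyde 12, which is isolated and reduced with NaBH(OAc)3, coming back to the route at 13.

## Further compounds

F1 | step 6 | triethyl{[(1S)-1-[3-(benzyloxy)-4-methoxyphenyl]prop-2-en-1-yl]oxy}silane | CC[Si](CC)(CC)O[C@H](c1ccc(OC)c(OCc2ccccc2)c1)C=C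
F2 | step 6 | triethyl{[(1S,2E)-1-[3-(benzyloxy)-4-methoxyphenyl]-3-nitroprop-2-en-1-yl]oxy}silane | CC[Si](CC)(CC)O[C@H](c1ccc(OC)c(OCc2ccccc2)c1)/C=C/[N+](=O)[O-]
F3 | step 7 | 1-[3-(benzyloxy)-4-methoxyphenyl]-3-{[(1S)-1-[3-(benzyloxy)-4-methoxyphenyl]prop-2-en-1-yl]oxy}propan-1-one | COc1ccc(C(=O)CCO[C@H](c2ccc(OC)c(OCc3ccccc3)c2)C=C)cc1OCc1ccccc1
F4 | step 8 | [3-(benzyloxy)-4-methoxyphenyl][(3S,4S,5S)-5-[3-(benzyloxy)-4-methoxyphenyl]-4-(dimethoxymethyl)oxolan-3-yl]methanone | COc1ccc(C(=O)[C@@H]2CO[C@H](c3ccc(OC)c(OCc4ccccc4)c3)[C@H]2C(OC)OC)cc1OCc1ccccc1
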